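**Retrosynthetic overview**
1. Dihydropyran (closed last): inverse-demand hetero-Diels–Alder between the strained E-C4=C5 bond of purchased (−)-β-caryophyllene (cyclobutane, nine-membered ring, C1 and C9 bought) and a 2-(3-methylbutylidene)-trione made in the flask by Knoevenagel condensation with isovaleraldehyde; C4, C5 and C1′ are relayed from C1/C9 in this one event.
2. Carbocycle (closed first): the tetramethylcyclohexanetrione ring is closed at the C(=O)–CMe2 bond of its doubly neopentyl ketone by Claisen (Dieckmann-type) attack of an isobutyryl γ-carbanion on the ester of open-chain methyl 2,2,6-trimethyl-3,5-dioxoheptanoate; closure, condensation and cycloaddition run as one operation.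
3. Enabling feature: the ring CH2 of the cyclohexane-1,3,5-trione (the carbon that becomes C3 of the dihydropyran), flanked by two C=O groups. In the open chain it makes the isobutyryl methine the γ-site of a 1,3-diketone dianion; after closure it ionises and shields the non-enolisable CMe2–CO–CMe2 ketone from retro-Claisen cleavage; it is then the Knoevenagel carbon. This is why the carbocycle is closed before the pyran exists.
4. The open-chain keto ester comes from methyl isobutyrate by two successive C-acylations (acetyl chloride, then isobutyryl chloride).
5. Ring order: six-membered carbocycle, then dihydropyran.

Key step: step 3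

Remark: the ring-fusion centres of the target match natural (−)-(1R,9S)-β-caryophyllene, which is used as bought; syncarpic acid is mirror-symmetric, so the two C(=O)–CMe2 bonds of its central ketone are equivalent and the bond closed in step 3 is the one next to the enone carbonyl of the target whichever flanking carbonyl later supplies the pyran oxygen.

Step 1
Reactants: 1 methyl isobutyrate (methyl 2-methylpropanoate)
Product: 2 methyl 2,2-dimethyl-3-oxobutanoate
Conditions: LDA (1.05 equiv), THF, −78 °C; enolate added to AcCl (1.5 equiv), THF, −78 °C
Reagents that add atoms: acetyl chloride, CC(=O)Cl
Why: Claisen-type C-acylation of a lithium ester enolate by an acid chloride; the α,α-disubstituted enolate reacts at carbon, inverse addition keeps it from deprotonating the acetyl group of the product, and no stereocentre is formed.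

Step 2
Reactants: 2 methyl 2,2-dimethyl-3-oxobutanoate
Product: 3 methyl 2,2,6-trimethyl-3,5-dioxoheptanoate
Conditions: 2 (2.0 equiv), LiHMDS (2.1 equiv), toluene–THF, 0 °C; isobutyryl chloride (1.0 equiv); 1 M HCl work-up, excess 2 recovered
Reagents that add atoms: isobutyryl chloride (2-methylpropanoyl chloride), CC(C)C(=O)Cl
Why: crossed Claisen-type acylation of a ketone enolate by an acid chloride (one-pot 1,3-diketone synthesis); the acetyl CH3 is the only enolisable site of 2, the product is converted at once into its lithium diketonate, which blocks bis-acylation and retro-Claisen cleavage, and no stereocentre is formed.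

Step 3
Reactants: 3 methyl 2,2,6-trimethyl-3,5-dioxoheptanoate; 4 isovaleraldehyde (3-methylbutanal); 5 (−)-β-caryophyllene
Product: 8 tomentodione B, via syncarpic acid 6 (not isolated), via alkylidene trione 7 (not isolated)
Conditions: LDA (2.3 equiv), THF, −78 → 25 °C; then AcOH (4 equiv), ethylenediammonium diacetate (EDDA, 10 mol %), 4 (1.5 equiv), 5 (2 equiv), 65 °C
Reagents that add atoms: none
Why: LDA converts 3 into its 1,3-diketonate and then removes the isobutyryl methine proton (the only γ-hydrogen, the other flank being quaternary), and this dianion carbon attacks the 1,6-related methyl ester and expels methoxide, closing the carbocycle at the C(=O)–CMe2 bond in a 6-(enolendo)-exo-trig Claisen (Dieckmann-type) condensation, the closest known reaction type being the acylation of β-diketone dianions by esters as in Claisen cyclisations of 3,5-dioxo esters to cyclohexane-1,3,5-triones. The closure should go to completion because the ring CH2 of 6 ionises at once, which also shields the hindered central ketone from retro-Claisen attack by LiOMe, and C- over O-acylation is secured by the far higher nucleophilicity of the dianion carbon. After acidification EDDA catalyses Knoevenagel condensation of that CH2 with 4 to the planar, electron-poor 1-oxadiene 7, which adds to the strained E-C4=C5 bond of 5 in an inverse-electron-demand hetero-Diels–Alder reaction that closes the dihydropyran by concerted [4+2] cycloaddition with O bound to the tertiary C4 and the alkylidene carbon to C5, a reactivity well established for β-caryophyllene with 2-alkylidene-1,3-diones and o-quinone methides. Suprafacial addition to the E-alkene fixes the C4 methyl trans to H-5, and the bought C1/C9 centres of the trans-fused cyclobutane, through the preferred conformers of the nine-membered ring, expose the 4Re,5Re face (the face that peracids attack on the way to natural caryophyllene oxide), which sets 4R,5S. The isobutyl centre (1′R, H-1′ cis to H-5) follows from the orientation in which the C4 methyl and the C6 methylene lie under the oxadiene. The step needs chemoselectivity for the endocyclic over the exocyclic alkene, secured by the strain and higher substitution of C4=C5, and facial and orientational selectivity that rests on substrate control alone, so the C1′ epimer and opposite-face adducts are to be expected as by-products to be removed by chromatography.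

**Compound list**
1 | methyl isobutyrate (methyl 2-methylpropanoate) | COC(=O)C(C)C | starting material
2 | methyl 2,2-dimethyl-3-oxobutanoate | COC(=O)C(C)(C)C(C)=O | intermediate
3 | methyl 2,2,6-trimethyl-3,5-dioxoheptanoate (keto–enol mixture, drawn as the diketone) | COC(=O)C(C)(C)C(=O)CC(=O)C(C)C | intermediate
4 | isovaleraldehyde (3-methylbutanal) | CC(C)CC=O | starting material
5 | (−)-β-caryophyllene, (1R,9S), 4E | C=C1CC/C=C(\C)CC[C@@H]2[C@@H]1CC2(C)C | starting material
6 | syncarpic acid (2,2,4,4-tetramethylcyclohexane-1,3,5-trione; formed as its lithium enolate, freed by AcOH, not isolated) | CC1(C)C(=O)CC(=O)C(C)(C)C1=O | intermediate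
7 | 2,2,4,4-tetramethyl-6-(3-methylbutylidene)cyclohexane-1,3,5-trione (not isolated) | CC(C)CC=C1C(=O)C(C)(C)C(=O)C(C)(C)C1=O | intermediate
8 | tomentodione B (dihydropyran fused to C4–C5 of the (1R,9S)-caryophyllane skeleton and to the tetramethylcyclohexenedione ring; 4R,5S,1′R; exocyclic methylene retained) | C=C1CC[C@H]2[C@@H](CC(C)C)C3=C(O[C@]2(C)CC[C@@H]2[C@@H]1CC2(C)C)C(C)(C)C(=O)C(C)(C)C3=O | target

**Totals and risks**
Total step count: 3. Longest linear sequence: 3 steps (1 → 2 → 3 → 8).

Most likely to fail, in order:

First, step 3. What may go wrong: incomplete γ-deprotonation or competing O-acylation (enol-lactone formation) in the dianion closure; Michael addition of a second trione to the alkylidene trione in the crowded one-pot medium; and facial or orientational selectivity that is too low to give a workable share of the desired diastereomer. Fallback: it sets out from 3 and comes back at 8. The ring closure is run alone under the same dianion Claisen conditions and syncarpic acid 6 is isolated by extraction into aqueous NaHCO3 and re-acidification. Compound 6 is then condensed with 4 and piperidine (CH2Cl2, 25 °C) to the isolable Mannich base 5-hydroxy-2,2,6,6-tetramethyl-4-[3-methyl-1-(piperidin-1-yl)butyl]cyclohex-4-ene-1,3-dione F1. Heating F1 with 5 in toluene/AcOH releases 7 slowly by loss of piperidine, so that its stationary concentration stays low and the cycloaddition to 8 can be optimised on its own (solvent, temperature) for diastereomer distribution.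

Second, step 2. What may go wrong: O-acylation of the ketone enolate, or acylation of the amide base instead of the enolate. Fallback: it sets out from 2 and comes back at 3. The lithium enolate of 2 (LDA, THF, −78 °C) is added to isobutyraldehyde in an aldol reaction, giving methyl 5-hydroxy-2,2,6-trimethyl-3-oxoheptanoate F2. Oxidation with Dess–Martin periodinane (CH2Cl2, 25 °C) then gives the 1,3-diketone 3; this sequence has no O- versus C-acylation issue.

Third, step 1. What may go wrong: proton transfer from the acetyl group of the product (or from acetyl chloride) to the ester enolate, which stalls conversion and leads to bis-acylation. Fallback: it sets out from 1 and comes back at 2. Compound 1 is converted (LDA, then TMSCl, THF, −78 → 25 °C) into the silyl ketene acetal 1-methoxy-2-methyl-1-(trimethylsilyloxy)prop-1-ene F3. This is C-acylated with acetyl chloride under neutral Mukaiyama-type conditions (CH2Cl2, cat. ZnCl2, 0 → 25 °C) to give 2 with no basic enolate present.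

Further compounds
F1 | step 3 | 5-hydroxy-2,2,6,6-tetramethyl-4-[3-methyl-1-(piperidin-1-yl)butyl]cyclohex-4-ene-1,3-dione (racemic Mannich base) | CC(C)CC(N1CCCCC1)C1=C(O)C(C)(C)C(=O)C(C)(C)C1=O
F2 | step 2 | methyl 5-hydroxy-2,2,6-trimethyl-3-oxoheptanoate (racemic) | COC(=O)C(C)(C)C(=O)CC(O)C(C)C
F3 | step 1 | 1-methoxy-2-methyl-1-(trimethylsilyloxy)prop-1-ene | COC(O[Si](C)(C)C)=C(C)C
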